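**Retrosynthetic overview**

1. Target 28 comes from flavone 26 by removal of two allyl and two silyl ethers. Ring C of 26 is closed last, at C4–C4a, by intramolecular Friedel–Crafts acylation of the (Z)-3-aryloxy-3-arylacrylic acid 24.
2. Feature: in ring A, C4a lies between the oxygen-bearing carbons C5 and C8a of a phloroglucinol nucleus whose two positions ortho to O1 are equivalent. It is therefore a strong and regiochemically unambiguous nucleophile for the acyl carbon C4.
3. Acid 24 comes from the O1–C2 bond, made by conjugate addition of 3,5-bis(allyloxy)phenol 22 to arylpropiolate 20. Propiolate 20 comes from aryl bromide 14 by Sonogashira coupling and acetylide carboxylation.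
4. The dihydrofuran ring on ring B is formed first, by 5-exo opening of the threo epoxy alcohol 8 by the phenoxide with inversion at C2. C3 is set by enantioselective alkenylzinc addition to aldehyde 5, and C2 by hydroxyl-directed epoxidation. The C7 prenyl group comes from a Claisen-derived allyl group by cross-metathesis, and the arene from 5-bromosalicylaldehyde 1.

Key step: step 15

Remark on the chemistry: both hydroxyl groups of ring B are carried as silyl ethers (benzylic TIPS, tertiary TES), because a free tertiary alcohol would not survive chloroformate acylation and acid chloride formation. A mixture of enol ether geometries in 23 and 24 is acceptable, since the E acylium ion can rotate into the Z ion that closes.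

Abbreviation used in names: ArB = (2S,3S)-7-(3-methylbut-2-en-1-yl)-2-[2-(triethylsilyloxy)propan-2-yl]-3-(triisopropylsilyloxy)-2,3-dihydro-1-benzofuran-5-yl.

**Route**

Step 1
Reactants: 1 5-bromosalicylaldehyde; 2 allyl bromide
Product: 3 2-(allyloxy)-5-bromobenzaldehyde
Conditions: K2CO3, DMF, rt → 50 °C
Reagents that add atoms: allyl bromide (2), C=CCBr
Why: Williamson ether synthesis, the phenoxide displacing bromide from the primary allylic carbon.

Step 2
Reactants: 3 2-(allyloxy)-5-bromobenzaldehyde
Product: 4 3-allyl-5-bromo-2-hydroxybenzaldehyde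
Conditions: N,N-diethylaniline, 190 °C, sealed tube
Reagents that add atoms: none
Why: Aromatic Claisen rearrangement ([3,3]-sigmatropic shift to the only free ortho position, then tautomerisation) places the three-carbon chain on the carbon that becomes C7 of the dihydrobenzofuran.

Step 3
Reactants: 4 3-allyl-5-bromo-2-hydroxybenzaldehyde; 2 allyl bromide
Product: 5 3-allyl-2-(allyloxy)-5-bromobenzaldehyde
Conditions: K2CO3, DMF, 60 °C
Reagents that add atoms: allyl bromide (2), C=CCBr
Why: Williamson ether synthesis; the allyl ether masks the phenol against the organozinc reagent and the peracid and is later removed under neutral conditions.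

Step 4
Reactants: 5 3-allyl-2-(allyloxy)-5-bromobenzaldehyde; 6 2-methylprop-1-enylmagnesium bromide
Product: 7 (1R)-1-[3-allyl-2-(allyloxy)-5-bromophenyl]-3-methylbut-2-en-1-ol
Conditions: 6, ZnCl2, THF, 0 °C, then 1,4-dioxane and filtration of the magnesium halide; (+)-MIB [3-exo-morpholinoisoborneol] (10 mol%), toluene, 0 °C; aq. NH4Cl
Reagents that add atoms: 2-methylprop-1-enylmagnesium bromide (6), CC(C)=C[Mg]Br
Why: Amino-alcohol-catalysed enantioselective addition of an alkenylzinc reagent to an aryl aldehyde; the (+)-MIB–zinc chelate should deliver the alkenyl group to the Re face (its enantiomer delivers to the Si face), which sets the carbinol carbon, the later C3 of the dihydrofuran, as R in 7.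

Step 5
Reactants: 7 (1R)-1-[3-allyl-2-(allyloxy)-5-bromophenyl]-3-methylbut-2-en-1-ol
Product: 8 (S)-[3-allyl-2-(allyloxy)-5-bromophenyl][(2R)-3,3-dimethyloxiran-2-yl]methanol
Conditions: mCPBA (1.05 equiv), NaHCO3, CH2Cl2, 0 °C
Reagents that add atoms: mCPBA, O=C(OO)c1cccc(Cl)c1
Why: Hydroxyl-directed Prilezhaev epoxidation: allylic 1,3-strain between the cis methyl group and the carbinol substituents holds the carbinol C–H in the alkene plane, so the hydrogen-bonded peracid attacks the face bearing OH and should give the threo (1S,2R) epoxy alcohol, while the trisubstituted alkene reacts far faster than the two monosubstituted allyl alkenes.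

Step 6
Reactants: 8 (S)-[3-allyl-2-(allyloxy)-5-bromophenyl][(2R)-3,3-dimethyloxiran-2-yl]methanol
Product: 10 (2S,3S)-7-allyl-5-bromo-2-(2-hydroxypropan-2-yl)-2,3-dihydro-1-benzofuran-3-ol, via phenolic epoxy alcohol 9 (not isolated)
Conditions: Pd(PPh3)4 (3 mol%), morpholine, THF, rt; then K2CO3, MeOH, rt
Reagents that add atoms: none
Why: Tsuji–Trost allyl transfer to morpholine frees the phenol, whose phenoxide opens the epoxide in a 5-exo-tet SN2 reaction at the secondary carbon with inversion, setting C2 as S and trans to the C3 hydroxyl (6-endo attack at the tertiary carbon is disfavoured under basic conditions).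

Step 7
Reactants: 10 (2S,3S)-7-allyl-5-bromo-2-(2-hydroxypropan-2-yl)-2,3-dihydro-1-benzofuran-3-ol; 11 2-methylbut-2-ene
Product: 12 (2S,3S)-5-bromo-2-(2-hydroxypropan-2-yl)-7-(3-methylbut-2-en-1-yl)-2,3-dihydro-1-benzofuran-3-ol
Conditions: second-generation Grubbs catalyst RuCl2(=CHPh)(H2IMes)(PCy3) (5 mol%), 2-methylbut-2-ene/CH2Cl2, 40 °C, sealed tube
Reagents that add atoms: 2-methylbut-2-ene (11), CC=C(C)C
Why: Olefin cross-metathesis of the terminal allyl group with excess 2-methylbut-2-ene gives the prenyl group with loss of propene; the free diol and the aryl bromide are tolerated.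

Step 8
Reactants: 12 (2S,3S)-5-bromo-2-(2-hydroxypropan-2-yl)-7-(3-methylbut-2-en-1-yl)-2,3-dihydro-1-benzofuran-3-ol
Product: 14 (2S,3S)-5-bromo-7-(3-methylbut-2-en-1-yl)-2-[2-(triethylsilyloxy)propan-2-yl]-3-(triisopropylsilyloxy)-2,3-dihydro-1-benzofuran, via mono-TIPS ether 13 (not isolated)
Conditions: TIPSOTf (1.2 equiv), 2,6-lutidine, CH2Cl2, −78 → 0 °C; then TESOTf (1.5 equiv), 0 °C → rt
Reagents that add atoms: triisopropylsilyl triflate, CC(C)[Si](C(C)C)(C(C)C)OS(=O)(=O)C(F)(F)F; triethylsilyl triflate, CC[Si](CC)(CC)OS(=O)(=O)C(F)(F)F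
Why: Silyl triflate silylation; the bulky TIPS triflate takes the secondary benzylic hydroxyl only, and the smaller TES triflate then silylates the tertiary hydroxyl.

Step 9
Reactants: 14 (2S,3S)-5-bromo-7-(3-methylbut-2-en-1-yl)-2-[2-(triethylsilyloxy)propan-2-yl]-3-(triisopropylsilyloxy)-2,3-dihydro-1-benzofuran; 15 trimethylsilylacetylene
Product: 16 trimethyl[(ArB)ethynyl]silane
Conditions: PdCl2(PhCN)2 (3 mol%), [HP(t-Bu)3]BF4 (6 mol%), CuI (3 mol%), i-Pr2NH, 1,4-dioxane, rt → 45 °C
Reagents that add atoms: trimethylsilylacetylene (15), C#C[Si](C)(C)C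
Why: Sonogashira coupling; the electron-rich but unhindered aryl bromide undergoes oxidative addition readily with the bulky trialkylphosphine catalyst.

Step 10
Reactants: 16 trimethyl[(ArB)ethynyl]silane
Product: 17 ArB–C≡CH [(2S,3S)-5-ethynyl-7-(3-methylbut-2-en-1-yl)-2-[2-(triethylsilyloxy)propan-2-yl]-3-(triisopropylsilyloxy)-2,3-dihydro-1-benzofuran]
Conditions: K2CO3 (0.2 equiv), MeOH/THF, rt
Reagents that add atoms: none
Why: Methanolysis of the alkynyl–silicon bond; the hindered alkyl silyl ethers are not cleaved by carbonate in methanol.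

Step 11
Reactants: 17 ArB–C≡CH; 18 methyl chloroformate
Product: 20 methyl 3-(ArB)prop-2-ynoate, via lithium acetylide 19 (not isolated)
Conditions: n-BuLi, THF, −78 °C; then ClCO2Me (excess), −78 → 0 °C
Reagents that add atoms: methyl chloroformate (18), COC(=O)Cl
Why: Deprotonation of the terminal alkyne and acylation of the acetylide with a chloroformate, the standard route to arylpropiolates.

Step 12
Reactants: 21 phloroglucinol; 2 allyl bromide
Product: 22 3,5-bis(allyloxy)phenol
Conditions: allyl bromide (2.0 equiv), K2CO3, DMF, 0 °C → rt; chromatographic separation from the mono- and triallyl ethers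
Reagents that add atoms: allyl bromide (2), C=CCBr
Why: Williamson ether synthesis run to the statistical diallyl stage; the three hydroxyl groups are equivalent, so only the degree of alkylation needs to be sorted.

Step 13
Reactants: 20 methyl 3-(ArB)prop-2-ynoate; 22 3,5-bis(allyloxy)phenol
Product: 23 methyl (2Z)-3-[3,5-bis(allyloxy)phenoxy]-3-(ArB)prop-2-enoate
Conditions: K2CO3, DMF, 70 °C
Reagents that add atoms: 3,5-bis(allyloxy)phenol (22), C=CCOc1cc(O)cc(OCC=C)c1
Why: Oxa-Michael addition of the phenoxide to the ynoate forms the O1–C2 bond; anti addition should place the aryloxy group cis to the ester (Z).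

Step 14
Reactants: 23 methyl (2Z)-3-[3,5-bis(allyloxy)phenoxy]-3-(ArB)prop-2-enoate
Product: 24 (2Z)-3-[3,5-bis(allyloxy)phenoxy]-3-(ArB)prop-2-enoic acid
Conditions: LiOH, THF/MeOH/H2O, rt; then 1 M HCl to pH 4, 0 °C
Reagents that add atoms: lithium hydroxide, [Li+].[OH-]
Why: Saponification of the methyl ester; the enol ether, allyl ethers and hindered silyl ethers are stable to hydroxide at rt.

Step 15
Reactants: 24 (2Z)-3-[3,5-bis(allyloxy)phenoxy]-3-(ArB)prop-2-enoic acid
Product: 26 5,7-bis(allyloxy)-2-(ArB)-4H-chromen-4-one, via acid chloride 25 (not isolated)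
Conditions: 1-chloro-N,N,2-trimethylprop-1-en-1-amine (1.0 equiv), CH2Cl2, 0 °C; then SnCl4 (1.1 equiv), 2,6-di-tert-butyl-4-methylpyridine, CH2Cl2, −78 → −40 °C
Reagents that add atoms: none
Why: The α-chloroenamine converts the acid into acid chloride 25 without liberating strong acid, SnCl4 ionises it to an acylium ion (a resonance hybrid with an oxocarbenium–ketene form), its carbon C4 is attacked by C4a of the tris-oxygenated ring, and loss of the proton to the hindered pyridine restores aromaticity. The closest known reaction type is the classical intramolecular Friedel–Crafts acylation of 3-aryloxycinnamic acids to flavones. Ring C closes as a six-membered ring at a carbon–carbon bond, exo with respect to the acyl C=O and endo with respect to the arene π bond. No stereocenter is formed, and C2 and C3 of the dihydrofuran are remote and held as ethers. The step needs site selectivity, which the symmetry of ring A secures because both positions ortho to O1 are identical and the position between the two allyloxy groups cannot reach C4; it also needs chemoselectivity over the prenyl alkene and the benzylic silyl ether, which the high nucleophilicity of ring A, the low temperature, the exact stoichiometry of the chloroenamine and the proton scavenger are expected to secure. Any E isomer can rotate about the former C=C bond in the acylium ion, so both geometries should converge on 26.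

Step 16
Reactants: 26 5,7-bis(allyloxy)-2-(ArB)-4H-chromen-4-one
Product: 27 5,7-dihydroxy-2-(ArB)-4H-chromen-4-one
Conditions: Pd(PPh3)4 (5 mol%), morpholine, THF, rt
Reagents that add atoms: none
Why: Tsuji–Trost deallylation: zerovalent palladium ionises both aryl allyl ethers and morpholine traps the allyl groups; the C-prenyl group and the silyl ethers are inert.

Step 17
Reactants: 27 5,7-dihydroxy-2-(ArB)-4H-chromen-4-one
Product: 28 5,7-dihydroxy-2-[(2S,3S)-3-hydroxy-2-(2-hydroxypropan-2-yl)-7-(3-methylbut-2-en-1-yl)-2,3-dihydro-1-benzofuran-5-yl]-4H-chromen-4-one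
Conditions: Bu4NF (TBAF, excess), THF, 0 °C → rt; aq. NH4Cl
Reagents that add atoms: none
Why: Fluoride-driven cleavage of the TIPS and TES ethers (strong Si–F bond) under conditions that do not ionise the benzylic alcohol, so C2 and C3 are untouched.

**Compound list**

1 | 5-bromosalicylaldehyde | O=Cc1cc(Br)ccc1O | starting material
2 | allyl bromide | C=CCBr | starting material
3 | 2-(allyloxy)-5-bromobenzaldehyde | O=Cc1cc(Br)ccc1OCC=C | intermediate
4 | 3-allyl-5-bromo-2-hydroxybenzaldehyde | O=Cc1cc(Br)cc(CC=C)c1O | intermediate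
5 | 3-allyl-2-(allyloxy)-5-bromobenzaldehyde | O=Cc1cc(Br)cc(CC=C)c1OCC=C | intermediate
6 | 2-methylprop-1-enylmagnesium bromide | CC(C)=C[Mg]Br | starting material
7 | (1R)-1-[3-allyl-2-(allyloxy)-5-bromophenyl]-3-methylbut-2-en-1-ol | CC(C)=C[C@@H](O)c1cc(Br)cc(CC=C)c1OCC=C | intermediate
8 | (S)-[3-allyl-2-(allyloxy)-5-bromophenyl][(2R)-3,3-dimethyloxiran-2-yl]methanol | CC1(C)O[C@@H]1[C@@H](O)c1cc(Br)cc(CC=C)c1OCC=C | intermediate
9 | 2-allyl-4-bromo-6-{(S)-[(2R)-3,3-dimethyloxiran-2-yl](hydroxy)methyl}phenol (not isolated) | CC1(C)O[C@@H]1[C@@H](O)c1cc(Br)cc(CC=C)c1O | intermediate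
10 | (2S,3S)-7-allyl-5-bromo-2-(2-hydroxypropan-2-yl)-2,3-dihydro-1-benzofuran-3-ol | C=CCc1cc(Br)cc2c1O[C@H](C(C)(C)O)[C@H]2O | intermediate
11 | 2-methylbut-2-ene | CC=C(C)C | starting material
12 | (2S,3S)-5-bromo-2-(2-hydroxypropan-2-yl)-7-(3-methylbut-2-en-1-yl)-2,3-dihydro-1-benzofuran-3-ol | CC(C)=CCc1cc(Br)cc2c1O[C@H](C(C)(C)O)[C@H]2O | intermediate
13 | 2-[(2S,3S)-5-bromo-7-(3-methylbut-2-en-1-yl)-3-(triisopropylsilyloxy)-2,3-dihydro-1-benzofuran-2-yl]propan-2-ol (not isolated) | CC(C)=CCc1cc(Br)cc2c1O[C@H](C(C)(C)O)[C@H]2O[Si](C(C)C)(C(C)C)C(C)C | intermediate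
14 | (2S,3S)-5-bromo-7-(3-methylbut-2-en-1-yl)-2-[2-(triethylsilyloxy)propan-2-yl]-3-(triisopropylsilyloxy)-2,3-dihydro-1-benzofuran | CC(C)=CCc1cc(Br)cc2c1O[C@H](C(C)(C)O[Si](CC)(CC)CC)[C@H]2O[Si](C(C)C)(C(C)C)C(C)C | intermediate
15 | trimethylsilylacetylene | C#C[Si](C)(C)C | starting material
16 | trimethyl[(ArB)ethynyl]silane | CC(C)=CCc1cc(C#C[Si](C)(C)C)cc2c1O[C@H](C(C)(C)O[Si](CC)(CC)CC)[C@H]2O[Si](C(C)C)(C(C)C)C(C)C | intermediate
17 | (2S,3S)-5-ethynyl-7-(3-methylbut-2-en-1-yl)-2-[2-(triethylsilyloxy)propan-2-yl]-3-(triisopropylsilyloxy)-2,3-dihydro-1-benzofuran | CC(C)=CCc1cc(C#C)cc2c1O[C@H](C(C)(C)O[Si](CC)(CC)CC)[C@H]2O[Si](C(C)C)(C(C)C)C(C)C | intermediate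
18 | methyl chloroformate | COC(=O)Cl | starting material
19 | lithium acetylide of 17 (not isolated) | CC(C)=CCc1cc(C#C[Li])cc2c1O[C@H](C(C)(C)O[Si](CC)(CC)CC)[C@H]2O[Si](C(C)C)(C(C)C)C(C)C | intermediate
20 | methyl 3-(ArB)prop-2-ynoate | CC(C)=CCc1cc(C#CC(=O)OC)cc2c1O[C@H](C(C)(C)O[Si](CC)(CC)CC)[C@H]2O[Si](C(C)C)(C(C)C)C(C)C | intermediate
21 | phloroglucinol | Oc1cc(O)cc(O)c1 | starting material
22 | 3,5-bis(allyloxy)phenol | C=CCOc1cc(O)cc(OCC=C)c1 | intermediate
23 | methyl (2Z)-3-[3,5-bis(allyloxy)phenoxy]-3-(ArB)prop-2-enoate | CC(C)=CCc1cc(/C(Oc3cc(OCC=C)cc(OCC=C)c3)=C/C(=O)OC)cc2c1O[C@H](C(C)(C)O[Si](CC)(CC)CC)[C@H]2O[Si](C(C)C)(C(C)C)C(C)C | intermediate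
24 | (2Z)-3-[3,5-bis(allyloxy)phenoxy]-3-(ArB)prop-2-enoic acid | CC(C)=CCc1cc(/C(Oc3cc(OCC=C)cc(OCC=C)c3)=C/C(=O)O)cc2c1O[C@H](C(C)(C)O[Si](CC)(CC)CC)[C@H]2O[Si](C(C)C)(C(C)C)C(C)C | intermediate
25 | (2Z)-3-[3,5-bis(allyloxy)phenoxy]-3-(ArB)prop-2-enoyl chloride (not isolated) | CC(C)=CCc1cc(/C(Oc3cc(OCC=C)cc(OCC=C)c3)=C/C(=O)Cl)cc2c1O[C@H](C(C)(C)O[Si](CC)(CC)CC)[C@H]2O[Si](C(C)C)(C(C)C)C(C)C | intermediate
26 | 5,7-bis(allyloxy)-2-(ArB)-4H-chromen-4-one | CC(C)=CCc1cc(-c2cc(=O)c3c(OCC=C)cc(OCC=C)cc3o2)cc2c1O[C@H](C(C)(C)O[Si](CC)(CC)CC)[C@H]2O[Si](C(C)C)(C(C)C)C(C)C | intermediate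
27 | 5,7-dihydroxy-2-(ArB)-4H-chromen-4-one | CC(C)=CCc1cc(-c2cc(=O)c3c(O)cc(O)cc3o2)cc2c1O[C@H](C(C)(C)O[Si](CC)(CC)CC)[C@H]2O[Si](C(C)C)(C(C)C)C(C)C | intermediate
28 | 5,7-dihydroxy-2-[(2S,3S)-3-hydroxy-2-(2-hydroxypropan-2-yl)-7-(3-methylbut-2-en-1-yl)-2,3-dihydro-1-benzofuran-5-yl]-4H-chromen-4-one | CC(C)=CCc1cc(-c2cc(=O)c3c(O)cc(O)cc3o2)cc2c1O[C@H](C(C)(C)O)[C@H]2O | target

**Step count**

Total steps: 17. Longest linear sequence: 16 steps (steps 1–11 and 13–17, from 5-bromosalicylaldehyde); step 12 is the single step of the ring A branch.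

**Steps most likely to fail**

1. Step 15 (ring closure by acylation). Under SnCl4 the benzylic silyl ether at C3 of the dihydrofuran may ionise, helped by the ring oxygen, and lose silanol to give a benzofuran. The Lewis acid may also trigger Claisen rearrangement of the allyl ethers or attack on the prenyl alkene faster than ring closure. The fallback closes ring C at O1–C2 without a Lewis acid; it sets out from alkyne 17 and comes back at 26. Bought 2,4,6-trihydroxybenzaldehyde is diallylated with 2 and K2CO3 in acetone to 2-hydroxy-4,6-bis(allyloxy)benzaldehyde F1, the chelated hydroxyl staying free. Its sodium phenoxide (NaH, THF) is treated at −78 °C with lithium acetylide 19, made from 17 and n-BuLi, to give the propargylic alcohol F2 as a mixture of carbinol epimers. MnO2 in CH2Cl2 oxidises this to the 2-hydroxyaryl ynone F3. Et2NH in EtOH at rt then adds to the ynone, and the phenol displaces the amine in a 6-endo oxa-Michael closure that should deliver 26.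

2. Step 4 (enantioselective alkenylation). Racemic background addition, promoted by residual magnesium halide or by chelation of zinc to the ortho allyloxy group, may lower the enantiomeric purity of 7 and of everything after it. The fallback sets the stereocenter by reduction instead of addition; it sets out from 5 and 6 and comes back at 7. Uncatalysed addition of 6 to 5 in THF at −78 °C gives the racemic alcohol F4, and MnO2 oxidises it to the aryl isobutenyl ketone F5. Corey–Bakshi–Shibata reduction with (S)-2-methyl-CBS-oxazaborolidine and catecholborane in toluene at −78 °C is then expected to return (R)-7, provided the twisted ortho-alkoxy aryl group acts as the larger substituent.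

3. Step 13 (phenoxide addition to the ynoate). The phloroglucinol-type phenoxide is ambident and may attack through carbon, or it may add too slowly to an ynoate deactivated by the electron-rich aryl group, so that decomposition competes. The fallback forms the C–O bond by copper-catalysed vinylation instead of conjugate addition; it sets out from 20 and comes back at 23. LiI and AcOH in MeCN at 60 °C add HI across the ynoate in the anti sense to give the (Z)-3-iodoacrylate F6. CuI, N,N-dimethylglycine and Cs2CO3 in 1,4-dioxane at 80 °C then couple this with phenol 22 with retention of alkene geometry to give 23.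

**Further compounds**

F1 | step 15 | 2-hydroxy-4,6-bis(allyloxy)benzaldehyde | O=Cc1c(O)cc(OCC=C)cc1OCC=C
F2 | step 15 | 1-[2-hydroxy-4,6-bis(allyloxy)phenyl]-3-(ArB)prop-2-yn-1-ol (carbinol epimers) | CC(C)=CCc1cc(C#CC(O)c3c(O)cc(OCC=C)cc3OCC=C)cc2c1O[C@H](C(C)(C)O[Si](CC)(CC)CC)[C@H]2O[Si](C(C)C)(C(C)C)C(C)C
F3 | step 15 | 1-[2-hydroxy-4,6-bis(allyloxy)phenyl]-3-(ArB)prop-2-yn-1-one | CC(C)=CCc1cc(C#CC(=O)c3c(O)cc(OCC=C)cc3OCC=C)cc2c1O[C@H](C(C)(C)O[Si](CC)(CC)CC)[C@H]2O[Si](C(C)C)(C(C)C)C(C)C
F4 | step 4 | racemic 1-[3-allyl-2-(allyloxy)-5-bromophenyl]-3-methylbut-2-en-1-ol | CC(C)=CC(O)c1cc(Br)cc(CC=C)c1OCC=C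
F5 | step 4 | 1-[3-allyl-2-(allyloxy)-5-bromophenyl]-3-methylbut-2-en-1-one | CC(C)=CC(=O)c1cc(Br)cc(CC=C)c1OCC=C
F6 | step 13 | methyl (2Z)-3-iodo-3-(ArB)prop-2-enoate | CC(C)=CCc1cc(/C(I)=C/C(=O)OC)cc2c1O[C@H](C(C)(C)O[Si](CC)(CC)CC)[C@H]2O[Si](C(C)C)(C(C)C)C(C)C
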